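**Retrosynthetic overview**

- The target is an acyclic C19 ester of 3-(4-hydroxyphenyl)propanoic acid. Its one benzene ring is bonded to C3 of the propanoate chain, the carbon β to the ester carbonyl C1, and the strategy rests on this aryl–C3 bond. There is no stereocentre.
- The ester C–O bond is traced back to nonadecan-1-ol 1 and acryloyl chloride 2, which give nonadecyl acrylate 3, so the C19 chain is in place before the C–C bond is made.
- Key disconnection: the aryl C1'–C3 bond is formed from 4-hydroxyphenylboronic acid 4 and acrylate 3 by rhodium-catalysed 1,4-addition, which gives the target 5 directly with the phenol unprotected.
- Rings: none is formed; the benzene ring is bought with 4.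

Key step: step 2

Remark: the rhodium-bound species of the catalytic cycle in step 2 are catalyst states, not free compounds, and are not numbered; the route has two steps, so the risk section ranks both.

**Step 1**
Reactants: 1 nonadecan-1-ol; 2 acryloyl chloride
Product: 3 nonadecyl acrylate
Conditions: Et3N (1.5 equiv), BHT (cat.), CH2Cl2, 0 °C to rt
Reagents that add atoms: none
Why: Nucleophilic acyl substitution (O-acylation of a primary alcohol by an acid chloride with an amine base) is fast at 0 °C, and the cold, inhibited conditions should keep the new acrylate from polymerising or taking up chloride or amine by conjugate addition.

**Step 2**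
Reactants: 3 nonadecyl acrylate; 4 4-hydroxyphenylboronic acid
Product: 5 nonadecyl 3-(4-hydroxyphenyl)propanoate
Conditions: [Rh(cod)OH]2 (2.5 mol%), 4 (2 equiv), degassed 1,4-dioxane/H2O (10:1), 50 °C, Ar
Reagents that add atoms: none
Why: The aryl group of 4 transmetalates from boron to the monovalent rhodium hydroxide, the aryl rhodium species inserts the C=C bond of 3 with the aryl carbon bonding to the terminal β carbon C3, and water protonates the oxa-π-allyl rhodium enolate at C2, which releases 5 and regenerates the rhodium hydroxide. The closest known reaction type is the Hayashi–Miyaura rhodium-catalysed conjugate addition of arylboronic acids to α,β-unsaturated esters. No ring is closed and no stereocentre is formed, since C2 and C3 both end as CH2 groups. The step needs 1,4-addition with protonolysis in place of β-hydride elimination to the cinnamate ester or protodeboronation of 4; the aqueous medium should make protonolysis of the enolate fast, the phosphine-free diene hydroxo catalyst transmetalates without added base at mild temperature, and the excess of 4 with 3 as limiting component leaves no spare acrylate to act as a hydride acceptor. The para relationship of hydroxyl and side chain is fixed by the C–B bond of 4, and the free phenol and the lipophilic nonadecyl ester should both survive the near-neutral conditions.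

**Compound list**

1 | nonadecan-1-ol | CCCCCCCCCCCCCCCCCCCO | starting material
2 | acryloyl chloride (prop-2-enoyl chloride) | C=CC(=O)Cl | starting material
3 | nonadecyl acrylate (nonadecyl prop-2-enoate) | CCCCCCCCCCCCCCCCCCCOC(=O)C=C | intermediate
4 | 4-hydroxyphenylboronic acid | OB(O)c1ccc(O)cc1 | starting material
5 | nonadecyl 3-(4-hydroxyphenyl)propanoate | CCCCCCCCCCCCCCCCCCCOC(=O)CCc1ccc(O)cc1 | target

**Step count**

Total steps: 2. Longest linear sequence: 2 steps (1 to 3 to 5).

**Steps most likely to fail**

The route has only two steps; both are ranked, the key step first.

1. Step 2. Protodeboronation of the electron-rich boronic acid may outrun transmetalation, the phenoxide may bind rhodium and slow turnover, or the rhodium enolate may undergo β-hydride elimination instead of protonolysis. Conversion would then stall or an unsaturated ester would form. The fallback sets out from 3 and replaces the conjugate addition by a Mizoroki–Heck coupling followed by hydrogenation. Acrylate 3 and 4-iodophenol (Oc1ccc(I)cc1), with Pd(OAc)2, P(o-tol)3 and Et3N in DMF at 90 °C, should give nonadecyl (E)-3-(4-hydroxyphenyl)prop-2-enoate F1 through oxidative addition to zerovalent palladium, insertion and β-hydride elimination. Hydrogenation of F1 with H2 (1 atm) over palladium on carbon (10% Pd/C) in EtOAc at rt should saturate the alkene without touching the ester or the phenol, and the route is rejoined at 5.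

2. Step 1. Radical oligomerisation of the acrylate during acylation or concentration, or conjugate addition of chloride or amine to the new acrylate, may erode the waxy product. The fallback sets out from 1 and introduces the double bond only after the ester is made. Alcohol 1 with 3-chloropropanoyl chloride (ClCCC(=O)Cl) and pyridine in CH2Cl2 at 0 °C should give nonadecyl 3-chloropropanoate F2, a saturated ester that can be purified and stored. Treatment of F2 with Et3N and a trace of BHT in toluene at 60 °C should effect E1cB dehydrochlorination, and the route is rejoined at 3.

**Further compounds**

F1 | step 2 | nonadecyl (E)-3-(4-hydroxyphenyl)prop-2-enoate | CCCCCCCCCCCCCCCCCCCOC(=O)/C=C/c1ccc(O)cc1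
F2 | step 1 | nonadecyl 3-chloropropanoate | CCCCCCCCCCCCCCCCCCCOC(=O)CCCl
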